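**Plan**

- Retrosynthesis: each ring is cut at the C–C bond between the enolised carbonyl carbon next to the CMe2 group and the ring carbon that carries the bridging CH2 (two retro-Dieckmann cuts). This unravels the target to one acyclic C27 bis(triacylmethane) dimethyl ester. That chain is cut at the two bonds from the triacylmethane carbons to the dimethylmalonyl carbonyls, and the resulting C15 tetraone at the two acyl bonds of its glutaryl core.
- Enabling feature: each ring is an enolised 2-acylcyclohexane-1,3,5-trione. Its C-3 (the enol carbon beside the non-enolisable quaternary C-4) is at the carboxylic acid oxidation level, and its C-2 is the α-carbon of the C-1 ketone. Because the two C-2 atoms share one CH2, the unit C-2/CH2/C-2' is the α,β,α' part of a glutaryl chain.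
- Forward: chain first, rings last. A twofold crossed Claisen condensation gives the tetraone, a twofold C-acylation with a dimethylmalonyl half-ester chloride completes the linear poly-β-carbonyl chain, and a twofold Dieckmann condensation closes both carbocycles in one operation. This copies the polyketide Claisen folding; no aromatic precursor, C-methylation or formaldehyde coupling is used.
- Stereochemistry: the target is achiral and has no stereocenter; only keto–enol tautomerism is involved, and it settles on acidic work-up.

Key step: step 4

Remark on the chemistry: the target and all 1,3-dicarbonyl intermediates are tautomeric mixtures. Each is written in one keto or enol form, and the CH centres of the triacylmethane units are enolised and carry no defined configuration.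

**Route**

Step 1
Reactants: 1 3-methylbutan-2-one; 2 dimethyl glutarate
Product: 3 2,12-dimethyltridecane-3,5,9,11-tetraone
Conditions: LiN(iPr)2 (LDA, 4.4 equiv), 1 (4.4 equiv), THF, −78 °C; then 2 (1 equiv), −78 °C → rt; 1 M HCl
Reagents that add atoms: none
Why: LDA deprotonates 1 kinetically at the methyl group, and the lithium enolate, used in excess so that half of it serves as base for the β-diketone formed, should attack both ester groups of 2 in a twofold crossed Claisen condensation; no stereocenter is formed.

Step 2
Reactants: 4 3-methoxy-2,2-dimethyl-3-oxopropanoic acid
Product: 5 methyl 3-chloro-2,2-dimethyl-3-oxopropanoate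
Conditions: (COCl)2 (1.2 equiv), DMF (cat.), CH2Cl2, 0 °C → rt; evaporate
Reagents that add atoms: oxalyl chloride, ClC(=O)C(=O)Cl
Why: Standard acid chloride formation through the chloroiminium species from DMF, with the methyl ester and the quaternary carbon inert and no ketene pathway open because there is no α-hydrogen; no stereocenter is formed.

Step 3
Reactants: 3 2,12-dimethyltridecane-3,5,9,11-tetraone; 5 methyl 3-chloro-2,2-dimethyl-3-oxopropanoate (2.2 equiv)
Product: 6 dimethyl 2,2,12,12-tetramethyl-4,10-bis(2-methylpropanoyl)-3,5,9,11-tetraoxotridecanedioate
Conditions: MgCl2 (2.2 equiv), pyridine (4.5 equiv), CH2Cl2, 0 °C → rt; cold 1 M HCl; used crude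
Reagents that add atoms: none
Why: MgCl2 and pyridine should turn each β-diketone unit of 3 into a chelated magnesium enolate that is acylated on its central carbon (soft-enolisation C-acylation of 1,3-dicarbonyl compounds by acid chlorides), giving the two triacylmethane units without setting a configurationally stable stereocenter.

Step 4
Reactants: 6 dimethyl 2,2,12,12-tetramethyl-4,10-bis(2-methylpropanoyl)-3,5,9,11-tetraoxotridecanedioate
Product: 8 albaspidin iBiB (the target), via half-cyclised keto ester 7 (not isolated)
Conditions: LiN(iPr)2 (LDA, 6 equiv), THF, −78 °C → rt; then 1 M HCl
Reagents that add atoms: none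
Why: LiN(iPr)2 first converts both triacylmethane units of 6 into triketonates and then removes one proton from each chain CH2 next to the C-5 and C-9 ketones; each carbanion so formed adds to the methyl ester carbonyl of its own arm, methoxide is expelled, and the new ring CH, now flanked by two carbonyls, is deprotonated at once, which makes each closure irreversible until the acid quench releases the enol form. The closest known reaction type is the Dieckmann condensation in its polyanion form, the intramolecular acylation of the terminal carbanion of a poly-β-carbonyl chain by an ester, which is the laboratory counterpart of the Claisen cyclisation by which polyketide synthases fold a poly-β-keto thioester into an acylphloroglucinol. Each of the two six-membered rings closes in a 6-(enolendo)-exo-trig mode, the first closure giving 7 and the second 8. No stereocenter is formed, and the labile CH centres of 6 end as sp2 carbons. The step needs deprotonation at the chain CH2 and not at the isobutyryl CH, which would lead to a tetramethyl ring, and this is secured by the kinetic preference of the hindered amide base for the secondary over the tertiary α-position and by the fact that only closure through the chain carbon gives a ring CH that can be deprotonated again. It also needs attack on the ester and not on a ketone, which is secured because every ketone is buried in a triketonate while the ester, having no α-hydrogen, cannot enolise and lies six atoms from the carbanion.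

**Compound list**

1 | 3-methylbutan-2-one | CC(C)C(C)=O | starting material
2 | dimethyl glutarate (dimethyl pentanedioate) | COC(=O)CCCC(=O)OC | starting material
3 | 2,12-dimethyltridecane-3,5,9,11-tetraone | CC(C)C(=O)CC(=O)CCCC(=O)CC(=O)C(C)C | intermediate
4 | 3-methoxy-2,2-dimethyl-3-oxopropanoic acid (monomethyl dimethylmalonate) | COC(=O)C(C)(C)C(O)=O | starting material
5 | methyl 3-chloro-2,2-dimethyl-3-oxopropanoate | COC(=O)C(C)(C)C(Cl)=O | intermediate
6 | dimethyl 2,2,12,12-tetramethyl-4,10-bis(2-methylpropanoyl)-3,5,9,11-tetraoxotridecanedioate (triketo form drawn; C-4 and C-10 enolised, no defined configuration) | COC(=O)C(C)(C)C(=O)C(C(=O)C(C)C)C(=O)CCCC(=O)C(C(=O)C(C)C)C(=O)C(C)(C)C(=O)OC | intermediate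
7 | methyl 7-[2,4-dihydroxy-3,3-dimethyl-5-(2-methylpropanoyl)-6-oxocyclohexa-1,4-dien-1-yl]-2,2-dimethyl-4-(2-methylpropanoyl)-3,5-dioxoheptanoate (half-cyclised keto ester, not isolated) | CC(C)C(=O)C1=C(O)C(C)(C)C(O)=C(CCC(=O)C(C(=O)C(C)C)C(=O)C(C)(C)C(=O)OC)C1=O | intermediate
8 | albaspidin iBiB, 2,2'-methylenebis[3,5-dihydroxy-4,4-dimethyl-6-(2-methylpropanoyl)cyclohexa-2,5-dien-1-one] (achiral) | CC(C)C(=O)C1=C(O)C(C)(C)C(O)=C(CC2=C(O)C(C)(C)C(O)=C(C(=O)C(C)C)C2=O)C1=O | target

**Step count and risks**

Total step count: 4. Longest linear sequence: 3 steps (steps 1, 3 and 4); step 2 is a one-step side branch.

Steps most likely to fail: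

1. Step 4 (twofold Dieckmann closure). The second deprotonation may take place in part at the isobutyryl CH, so that closure runs toward a tetramethyl ring. The sequence may also stall after the first closure because of charge build-up and aggregation of the polyanion, or the triacylmethane may be cleaved by the liberated methoxide. Fallback, which reverses the order of bond formation and sets out from 3: the tetra-anion of 3 (LiN(iPr)2 in excess, THF, 0 °C; deprotonation at C-4/C-10 and at the chain carbons C-6/C-8) would be acylated at its two terminal carbanions by dimethyl 2,2-dimethylmalonate (COC(=O)C(C)(C)C(=O)OC), the known ester acylation of β-diketone dianions. This gives dimethyl 2,2,8,8-tetramethyl-4,6-bis(4-methyl-3-oxopentanoyl)-3,7-dioxononanedioate F1. On heating with NaOMe in MeOH, the central carbon of each remaining β-diketone unit of F1 would close onto the neighbouring ester, the known cyclisation of 5,7-dioxo esters to 2-acylcyclohexane-1,3-diones. Each ring is then completed through its acyl-bearing carbon, where closure through the isobutyryl CH would need an eight-membered ring. Acidification returns the route at 8.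

2. Step 3 (twofold C-acylation). The hindered acid chloride may react at oxygen instead of carbon, the second acylation may remain incomplete, or the triacylmethane may lose an acyl group during work-up. Fallback, which exchanges the roles of the partners and sets out from 1: the lithium enolate of 1 (LiN(iPr)2, THF, −78 °C) would be acylated once by dimethyl 2,2-dimethylmalonate in a crossed Claisen condensation to give methyl 2,2,6-trimethyl-3,5-dioxoheptanoate F2. Two equivalents of F2 would then be C-acylated under MgCl2/pyridine by the unhindered glutaryl dichloride (ClC(=O)CCCC(=O)Cl), so that the hindered component is the nucleophile. This returns the route at 6.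

3. Step 1 (twofold Claisen condensation). After the first condensation the diketonate may attack the remaining ester of its own chain and close to a 2-acylcyclohexane-1,3-dione, or the second condensation may remain incomplete. Fallback, which moves the bond formation from the acyl carbons to the central CH2 and sets out from 1: a crossed Claisen condensation of 1 with ethyl acetate (NaH, THF) would give 5-methylhexane-2,4-dione F3. Its dianion (LiN(iPr)2, 2 equiv, THF, 0 °C) would be alkylated twofold at the terminal methyl carbon by diiodomethane (ICI, 0.5 equiv), the known twofold alkylation of β-diketone dianions by dihalides. This returns the route at 3.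

**Further compounds**

F1 | step 4 | dimethyl 2,2,8,8-tetramethyl-4,6-bis(4-methyl-3-oxopentanoyl)-3,7-dioxononanedioate | COC(=O)C(C)(C)C(=O)C(CC(C(=O)C(C)(C)C(=O)OC)C(=O)CC(=O)C(C)C)C(=O)CC(=O)C(C)C
F2 | step 3 | methyl 2,2,6-trimethyl-3,5-dioxoheptanoate | COC(=O)C(C)(C)C(=O)CC(=O)C(C)C
F3 | step 1 | 5-methylhexane-2,4-dione | CC(=O)CC(=O)C(C)C
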